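Remark on the chemistry: the rings are lettered A (terminal 3,5-dioxygenated ring), B, C and D (2,4,6-trioxygenated ring). Ring B C1 carries the oxygen to ring A, C2 and C4 carry hydroxyls, and C6 carries the oxygen to ring C. Ring C C1 carries the oxygen to ring B, C2, C4 and C6 carry hydroxyls, and C5 carries the bond to ring D. Compounds 1, 3, 7, 8 and 14 are assumed to be catalogue chemicals. The structures of the key-step precursor and product were checked atom by atom against the target and need no correction. What is changed is the access to the precursor (a formyl group on ring C as latent oxygen, so no symmetric biaryl has to be monofunctionalised and no organolithium is needed) and the conversion of the nitro group into the ring A ether.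

## Structural features

- The target (C24H18O12) consists of four benzene rings and nothing else. Ring A (3,5-dihydroxyphenyl) is joined through an ether oxygen to C1 of ring B, ring B C6 is joined through a second ether oxygen to C1 of ring C, and ring C C5 is bonded directly to C1 of ring D (2,4,6-trihydroxyphenyl).
- Rings B and C each carry three contiguous oxygenated carbons (C6, C1, C2) plus one more oxygen at C4, so both ether oxygens sit between two other oxygen substituents.
- There is no stereocentre. The C–D biaryl bond has four ortho oxygens, but ring D is symmetric about that bond, so no atropisomers exist and nothing has to be controlled stereochemically.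
- The fragile part is the set of ten free phenols on very electron-rich rings. They are easily oxidised by air, especially on the 1,2,3-trioxygenated rings B and C, and their free CH positions are open to electrophiles. The phenols therefore have to stay masked until the last step.
- The real difficulties are three: the two diaryl ether bonds at doubly flanked positions, the tetra-ortho-substituted biaryl bond, and telling ring C from ring D, which differ only by the oxygen at ring C C1.
- The key step uses the fact that ring B C1 lies between the oxygen-bearing carbons C2 and C6. A nitro group placed at C1 makes both neighbours electrophilic towards two different oxygen nucleophiles and is afterwards exchanged for the C1 oxygen that carries ring A.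

## Logic of the disconnections

16 is traced to 15 by cutting the ten O–CH3 bonds in the reverse sense. The free polyphenol cannot be carried through base, copper or diazonium chemistry, whereas methyl ethers survive every planned condition and come with the purchased building blocks. The gain is that every intermediate is a neutral compound that can be chromatographed. The demand is one exhaustive dealkylation that leaves both diaryl ethers and the biaryl bond intact.

15 is cut at the bond between the ring B C1 oxygen and ring A, giving 13 and 14. The cut is made on the ring A side of the oxygen so that the flanked ring B oxygen acts as nucleophile and the unhindered ring A as electrophile. The gain is the removal of a whole ring that can be bought as a simple aryl halide. The forward step must be a C–O coupling that tolerates a phenoxide substituted on both sides and oxidisable in air.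

13 is traced through 11 to 10 by exchanging the C1–O bond for a C1–N bond and then for the nitro group. An oxygen at C1 would make ring B a poor electrophile, whereas a nitro group at C1 is exactly what activates C2 and C6. The gain is that ring B can enter as an electron-poor, symmetric building block. The demand is a nitrogen-to-oxygen exchange at an electron-rich, di-ortho-substituted carbon, done without isolating a diazonium salt.

10 is cut at two C–O bonds of ring B, the C6–O bond to ring C and the C2–O bond to methyl, giving 6, 7 and 8. Both carbons are ortho to the nitro group, so both bonds can be made by addition–elimination in one flask. The gain is the largest of the route: ring B with its full 1,2,4,6 pattern and the B–C ether arrive in one convergent operation from a symmetric electrophile. The demand is that the first displacement stops cleanly after one fluoride.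

6 is traced to 4 by exchanging the ring C C1–O bond for a C1–CHO bond. A formyl group marks ring C alone, so the two rings of the biaryl are never equivalent and no statistical monofunctionalisation is required. The gain is an unambiguous position for the oxygen. The demand is that the aryl group, not hydride, migrates in the peroxide rearrangement.

4 is cut at the biaryl bond between ring C C5 and ring D C1, giving 2 and 3. This separates two simple, fully substituted benzene building blocks. The demand is a cross-coupling that forms a tetra-ortho-substituted biaryl faster than the boron partner is lost.

2 is cut at its C–Br bond to give 1. The free ring position is activated by all three methoxy groups and is meta to the formyl group, so a plain electrophilic bromination with one equivalent of reagent suffices.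

## Other disconnections considered

Alternative 1: Here ring A is dismantled instead of the O–ring A bond. Cutting C1–C6 and C2–C3 of ring A leads to the ring B ethynyl ether A1 and the cyclobutenone A2.

- Forward key step: heating A1 with A2 should open A2 to a vinylketene, which adds [2+2] to the electron-rich alkyne of A1. The new vinylcyclobutenone reopens, closes by 6π electrocyclisation and tautomerises to the diaryl ether A3 (Danheiser benzannulation).
- In its favour: the hindered aryl–oxygen bond is never made by coupling, because the oxygen sits on ring B from the start. No nitrogen-to-oxygen exchange and no diazonium stage are needed. On this point the alternative is better than the chosen plan. The 1,3,5-oxygen pattern of ring A arises regiospecifically and no metal catalyst is required.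
- Against it: A1 is the ynol ether of a flanked, electron-rich phenol and would need several steps through a haloalkenyl ether, and it is thermally delicate. A2 must be prepared as well. The annulation is spent on the one ring that can be bought fully oxygenated as 14. The B–C ether and the biaryl remain unsolved, and the ring B C6 oxygen (benzyl-protected in A3) would later have to attack a ring C electrophile flanked by two oxygens, which is the harder polarity. The distinct ethyl, benzyl and free-hydroxyl groups of A3 are of no use because every oxygen ends as a phenol.
- Comparison: structurally it delivers the same A–B ether as step 7. Mechanistically it is a clean pericyclic cascade but needs heat on a sensitive substrate. In step economy it is poorer, several steps for a bond that step 7 makes in one.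

Alternative 2: Here one ring bond next to the biaryl carbon is cut in each of rings C and D. Both arenes unfold into a bis-pyrone such as A4, whose two bridge carbons become the two biaryl carbons.

- Forward key step: alkoxide should open both lactones. In each arm the bridge carbon then attacks its own ester carbon in a Claisen-type condensation, and loss of alkoxide and enolisation give the biaryl A5.
- In its favour: the biaryl bond is an ordinary sp3–sp3 bond before aromatisation, so no tetra-ortho cross-coupling and no palladium are needed. On this point it is at least the equal of step 2 and arguably better. Two rings are formed in one operation along a polyketide-like path.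
- Against it: A5 is symmetric, has four equivalent free hydroxyls and lacks the ring C C1 oxygen. That oxygen would have to be introduced afterwards on one of four equivalent CH positions, which brings back the statistical monofunctionalisation that the formyl handle of 4 avoids. The bridge carbon is less acidic than the methylene between ketone and enol ether in each opened arm, so other condensation modes may compete, and both arms must cyclise correctly in the same molecule. The hydroxyl/methoxy differentiation of A5 is not needed.
- Comparison: the step count to the biaryl core is similar to steps 1 and 2. Remethylation, monofunctionalisation and oxidation would then make the way to 6 longer than the chosen three steps.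

Alternative 3: Here the C3–C4 bond of ring C is cut, tracing ring C to the silylated vinylcyclobutenone A6, which already carries ring D.

- Forward key step: thermolysis of A6 should open the four-membered ring to a dienylketene. The vinyl terminus closes onto the ketene carbon by 6π electrocyclisation, and tautomerisation gives A7 (Moore-type ring expansion).
- In its favour: every oxygen of ring C is placed without regiochemical doubt and all are differentiated. The C1 oxygen, the nucleophile of the chosen key step, is present as a silyl ether. The C5–ring D bond would come from addition of an aryl organometallic to a squaric ester and not from a hindered cross-coupling. In regiochemical certainty and in avoiding the tetra-ortho coupling it is the equal of, or better than, steps 1–3. It also converges with the chosen plan: after methylation of the C4 phenol and desilylation, a phenol of the same type as 6 would enter step 4, with the ethoxy group removed in the final dealkylation.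
- Against it: the sequence to such a phenol is long. It needs aryl addition, rearrangement to the aryl cyclobutenedione, addition of a lithiated enol ether at low temperature, silylation, thermolysis, methylation and desilylation, about seven steps against three. It uses pyrophoric alkyllithium reagents and sensitising squarates, so it is the less safe option.
- Comparison: structurally equal, mechanistically reliable and catalyst-free, but clearly inferior in step economy and safety.

Key step: step 4

## Route

Step 1
Reactants: 1 2,4,6-trimethoxybenzaldehyde
Product: 2 3-bromo-2,4,6-trimethoxybenzaldehyde
Conditions: NBS (1.0 equiv), MeCN, 0 °C to rt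
Reagents that add atoms: N-bromosuccinimide, O=C1CCC(=O)N1Br
Why: Electrophilic aromatic bromination; C3 and C5 are the only free positions, are equivalent, and are ortho/para to all three methoxy groups and meta to the formyl group, so one equivalent of NBS should give the mono-bromide.

Step 2
Reactants: 2 3-bromo-2,4,6-trimethoxybenzaldehyde; 3 (2,4,6-trimethoxyphenyl)boronic acid
Product: 4 2,2',4,4',6,6'-hexamethoxybiphenyl-3-carbaldehyde
Conditions: 3 (2 equiv), Pd(OAc)2 (5 mol%), SPhos (10 mol%), K3PO4, toluene/H2O, 100 °C
Reagents that add atoms: none
Why: Suzuki–Miyaura coupling; the bulky electron-rich phosphine SPhos supports oxidative addition of zerovalent palladium into the flanked C–Br bond and reductive elimination to a tetra-ortho-substituted biaryl, and the excess of 3 offsets protodeboronation. The formyl group makes the bromide the electron-poorer partner and marks ring C for the later oxygen; no stereogenic axis arises because ring D is symmetric.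

Step 3
Reactants: 4 2,2',4,4',6,6'-hexamethoxybiphenyl-3-carbaldehyde
Product: 6 2,2',4,4',6,6'-hexamethoxybiphenyl-3-ol, via aryl formate 5 (not isolated)
Conditions: 30% aq. H2O2, H2SO4 (cat.), MeOH, rt
Reagents that add atoms: hydrogen peroxide, OO
Why: Dakin oxidation (Baeyer–Villiger type); the peroxide adduct of the aldehyde rearranges with migration of the electron-rich, doubly ortho-methoxylated aryl group in preference to hydride, and the formate 5 is methanolysed in the same acidic medium.

Step 4
Reactants: 6 2,2',4,4',6,6'-hexamethoxybiphenyl-3-ol; 7 1,3-difluoro-5-methoxy-2-nitrobenzene; 8 sodium methoxide
Product: 10 3-(3,5-dimethoxy-2-nitrophenoxy)-2,2',4,4',6,6'-hexamethoxybiphenyl, via fluoro nitro diaryl ether 9 (not isolated)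
Conditions: 7 (1.1 equiv), K2CO3, DMF, rt to 50 °C until 6 is consumed; then 8 (2 equiv, solution in MeOH), 0 °C to rt, same flask
Reagents that add atoms: none
Why: Carbonate deprotonates 6 and the phenoxide oxygen adds to one of the two equivalent fluorine-bearing carbons of 7, giving a Meisenheimer adduct whose charge is taken up by the adjacent nitro group; fluoride then departs to give 9. Methoxide repeats the addition–elimination at the remaining C–F carbon of 9 to give 10; the closest known reaction type is the stepwise nucleophilic aromatic substitution of 2,6-difluoronitrobenzenes by a phenoxide and then an alkoxide. No ring is closed and no stereocentre is formed; the two new bonds are ring B C6–O (to ring C) and ring B C2–O (to methyl). Site selectivity is not an issue in the first stage because the fluorides of 7 are equivalent, and the phenoxide of 6 can react only at oxygen because its ortho and para carbons are all substituted. The selectivity that matters is mono- against bis-aryloxylation, which should be secured by the near 1:1 stoichiometry with a slight excess of 7, by donation from the new aryloxy oxygen onto the very carbons that would carry the charge of a second adduct, by the twist it forces on the nitro group, and by the bulk of the biaryl phenoxide. Methanol and methoxide are withheld until 6 is consumed so that they cannot compete for 7, and the small, strong methoxide then overcomes the deactivation of 9 at or below room temperature. Fluoride is a far better leaving group than aryloxide or methoxide in addition–elimination, so methoxide should attack the C–F carbon and not exchange the ether just formed. The polarity, with ring B as electrophile and the flanked ring C phenol as nucleophile, is the one in which di-ortho-substituted phenols are most reliable.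

Step 5
Reactants: 10 3-(3,5-dimethoxy-2-nitrophenoxy)-2,2',4,4',6,6'-hexamethoxybiphenyl
Product: 11 2-[(2,2',4,4',6,6'-hexamethoxybiphenyl-3-yl)oxy]-4,6-dimethoxyaniline
Conditions: H2 (1 atm), Pd/C (10 wt%), EtOAc/MeOH, rt
Reagents that add atoms: none
Why: Catalytic hydrogenation of an aryl nitro group; methyl ethers, diaryl ethers and the biaryl are inert and no halogen remains. The electron-rich aniline should be used directly.

Step 6
Reactants: 11 2-[(2,2',4,4',6,6'-hexamethoxybiphenyl-3-yl)oxy]-4,6-dimethoxyaniline
Product: 13 2-[(2,2',4,4',6,6'-hexamethoxybiphenyl-3-yl)oxy]-4,6-dimethoxyphenol, via arenediazonium hydrogen sulfate 12 (not isolated)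
Conditions: NaNO2, aq. H2SO4/MeCN, 0 °C; then Cu(NO3)2 (large excess), Cu2O (cat.), H2O, rt
Reagents that add atoms: sodium nitrite, [Na+].[O-]N=O (second nitrogen of 12 only); water, O (phenol oxygen of 13)
Why: Diazotisation followed by copper-mediated hydroxydediazoniation (Sandmeyer-type hydroxylation); monovalent copper reduces the diazonium ion to an aryl radical, which is captured by hydrated divalent copper to give the phenol and regenerate monovalent copper. This runs at room temperature in dilute solution, so 12 is neither isolated nor heated in acid, and radical closure onto ring C is disfavoured because both ortho positions of ring C are substituted.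

Step 7
Reactants: 13 2-[(2,2',4,4',6,6'-hexamethoxybiphenyl-3-yl)oxy]-4,6-dimethoxyphenol; 14 1-iodo-3,5-dimethoxybenzene
Product: 15 3-[2-(3,5-dimethoxyphenoxy)-3,5-dimethoxyphenoxy]-2,2',4,4',6,6'-hexamethoxybiphenyl
Conditions: CuI (10 mol%), picolinic acid (20 mol%), K3PO4, DMSO, 90 °C, argon
Reagents that add atoms: none
Why: Ullmann-type diaryl ether synthesis with a CuI/picolinic acid catalyst, a system suited to ortho-substituted phenols; the flanked, electron-rich phenoxide of 13 is the nucleophile and the unhindered iodide 14 the electrophile. Exclusion of air protects the oxidisable phenol.

Step 8
Reactants: 15 3-[2-(3,5-dimethoxyphenoxy)-3,5-dimethoxyphenoxy]-2,2',4,4',6,6'-hexamethoxybiphenyl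
Product: 16 3-[2-(3,5-dihydroxyphenoxy)-3,5-dihydroxyphenoxy]biphenyl-2,2',4,4',6,6'-hexol (CNP0210555.0)
Conditions: BBr3 (excess), CH2Cl2, −78 °C to rt; then H2O, 0 °C; work-up under argon
Reagents that add atoms: none
Why: Lewis-acid ether cleavage; BBr3 coordinates each methoxy oxygen and bromide removes the methyl group by SN2 attack, whereas the diaryl ether and biaryl bonds offer no sp3 carbon and stay intact. Hydrolysis of the boron aryloxides releases the ten phenols.

## Compound list

1 | 2,4,6-trimethoxybenzaldehyde | COc1cc(OC)c(C=O)c(OC)c1 | starting material
2 | 3-bromo-2,4,6-trimethoxybenzaldehyde | COc1cc(OC)c(C=O)c(OC)c1Br | intermediate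
3 | (2,4,6-trimethoxyphenyl)boronic acid | COc1cc(OC)c(B(O)O)c(OC)c1 | starting material
4 | 2,2',4,4',6,6'-hexamethoxybiphenyl-3-carbaldehyde | COc1cc(OC)c(-c2c(OC)cc(OC)cc2OC)c(OC)c1C=O | intermediate
5 | 2,2',4,4',6,6'-hexamethoxybiphenyl-3-yl formate | COc1cc(OC)c(-c2c(OC)cc(OC)cc2OC)c(OC)c1OC=O | intermediate
6 | 2,2',4,4',6,6'-hexamethoxybiphenyl-3-ol | COc1cc(OC)c(-c2c(OC)cc(OC)cc2OC)c(OC)c1O | intermediate
7 | 1,3-difluoro-5-methoxy-2-nitrobenzene | COc1cc(F)c([N+](=O)[O-])c(F)c1 | starting material
8 | sodium methoxide | [Na+].[O-]C | starting material
9 | 3-(3-fluoro-5-methoxy-2-nitrophenoxy)-2,2',4,4',6,6'-hexamethoxybiphenyl | COc1cc(F)c([N+](=O)[O-])c(Oc2c(OC)cc(OC)c(-c3c(OC)cc(OC)cc3OC)c2OC)c1 | intermediate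
10 | 3-(3,5-dimethoxy-2-nitrophenoxy)-2,2',4,4',6,6'-hexamethoxybiphenyl | COc1cc(OC)c([N+](=O)[O-])c(Oc2c(OC)cc(OC)c(-c3c(OC)cc(OC)cc3OC)c2OC)c1 | intermediate
11 | 2-[(2,2',4,4',6,6'-hexamethoxybiphenyl-3-yl)oxy]-4,6-dimethoxyaniline | COc1cc(OC)c(N)c(Oc2c(OC)cc(OC)c(-c3c(OC)cc(OC)cc3OC)c2OC)c1 | intermediate
12 | 2-[(2,2',4,4',6,6'-hexamethoxybiphenyl-3-yl)oxy]-4,6-dimethoxybenzenediazonium hydrogen sulfate | COc1cc(OC)c([N+]#N)c(Oc2c(OC)cc(OC)c(-c3c(OC)cc(OC)cc3OC)c2OC)c1.OS(=O)(=O)[O-] | intermediate
13 | 2-[(2,2',4,4',6,6'-hexamethoxybiphenyl-3-yl)oxy]-4,6-dimethoxyphenol | COc1cc(OC)c(O)c(Oc2c(OC)cc(OC)c(-c3c(OC)cc(OC)cc3OC)c2OC)c1 | intermediate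
14 | 1-iodo-3,5-dimethoxybenzene | COc1cc(I)cc(OC)c1 | starting material
15 | 3-[2-(3,5-dimethoxyphenoxy)-3,5-dimethoxyphenoxy]-2,2',4,4',6,6'-hexamethoxybiphenyl | COc1cc(OC)cc(Oc2c(OC)cc(OC)cc2Oc2c(OC)cc(OC)c(-c3c(OC)cc(OC)cc3OC)c2OC)c1 | intermediate
16 | 3-[2-(3,5-dihydroxyphenoxy)-3,5-dihydroxyphenoxy]biphenyl-2,2',4,4',6,6'-hexol | Oc1cc(O)cc(Oc2c(O)cc(O)cc2Oc2c(O)cc(O)c(-c3c(O)cc(O)cc3O)c2O)c1 | target

## Step count and least certain steps

Total step count: 8. Longest linear sequence: 8 steps (1 to 16); compounds 3, 7, 8 and 14 enter as purchased building blocks.

Step 4 (key step). The most likely failure is loss of mono-selectivity in the first displacement. Either a second phenoxide displaces the remaining fluoride of 9 before methoxide is added, or the hindered phenoxide reacts so slowly that methoxide later consumes unreacted 7 and leaves 6 behind. Both follow from the two substitution rates not being far enough apart. The fallback reverses the order of the nucleophiles in two separate operations. Starting from 7 and 8, one fluoride is replaced at low temperature (one equivalent of 8, THF/MeOH, −20 °C) to give 1-fluoro-3,5-dimethoxy-2-nitrobenzene F1, which is isolated. Its single remaining fluoride is then displaced by the phenoxide of 6 (Cs2CO3, DMSO, 80–100 °C), and the route is rejoined at 10. Bis-aryloxylation is then impossible by construction, at the price of a slower, hotter substitution.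

Step 2. Protodeboronation of 3 may outrun transmetalation at the doubly flanked palladium centre, and reductive loss of bromine from 2 may accompany it, because four ortho substituents slow the productive pathway. The fallback replaces boron by zinc. Starting from 2, a Negishi coupling with (2,4,6-trimethoxyphenyl)zinc iodide F2 (zinc dust and LiCl inserted into purchased 2-iodo-1,3,5-trimethoxybenzene in THF) under Pd2(dba)3/RuPhos in THF/NMP at 70–100 °C returns to the route at 4. Arylzinc halides do not protodemetalate under these conditions and tolerate the formyl group.

Step 6. The aryl radical or the diazonium ion may be diverted to reduction (hydrogen in place of the diazonium group) or to tar, and the very electron-rich phenol may be oxidised further by divalent copper. The fallback avoids the free phenol and reverses the polarity of the last ether bond. Starting from 11, the diazonium salt 12 is generated as before and quenched with aqueous KI to give 3-(2-iodo-3,5-dimethoxyphenoxy)-2,2',4,4',6,6'-hexamethoxybiphenyl F3. This iodide is coupled with purchased 3,5-dimethoxyphenol (CuI, picolinic acid, K3PO4, DMSO, 110 °C), and the route is rejoined at 15, replacing steps 6 and 7.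

Step 7. The copper-catalysed coupling may stall because the phenoxide of 13 is flanked on both sides, leaving time for oxidative degradation of the phenol and for reduction of 14. The fallback is a metal-free arylation with a hypervalent iodine electrophile. Compound 14 is oxidised (mCPBA, TsOH·H2O, MeCN) and condensed with 1,3,5-trimethoxybenzene to give (3,5-dimethoxyphenyl)(2,4,6-trimethoxyphenyl)iodonium 4-methylbenzenesulfonate F4. Treatment of 13 with t-BuOK and F4 in THF at rt to 40 °C should transfer the less electron-rich 3,5-dimethoxyphenyl group by ligand coupling, and the route is rejoined at 15.

Step 8. Cleavage of ten ethers may stop short at hindered positions, the bromomethane set free may C-methylate the electron-rich rings, and the free polyphenol may be lost to air oxidation during isolation. The fallback changes both the dealkylation and the isolation. Starting from 15, AlCl3 with ethanethiol in CH2Cl2 transfers the methyl groups to sulfur. The crude polyphenol is acetylated at once (Ac2O, pyridine) to the decaacetate F5 of 16, which is stable and can be purified on silica. Acid-catalysed methanolysis (HCl in MeOH, argon) then returns to the route at 16.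

## Further compounds

F1 | step 4 | 1-fluoro-3,5-dimethoxy-2-nitrobenzene | COc1cc(F)c([N+](=O)[O-])c(OC)c1
F2 | step 2 | (2,4,6-trimethoxyphenyl)zinc iodide | COc1cc(OC)c([Zn]I)c(OC)c1
F3 | step 6 | 3-(2-iodo-3,5-dimethoxyphenoxy)-2,2',4,4',6,6'-hexamethoxybiphenyl | COc1cc(OC)c(I)c(Oc2c(OC)cc(OC)c(-c3c(OC)cc(OC)cc3OC)c2OC)c1
F4 | step 7 | (3,5-dimethoxyphenyl)(2,4,6-trimethoxyphenyl)iodonium 4-methylbenzenesulfonate | COc1cc(OC)cc([I+]c2c(OC)cc(OC)cc2OC)c1.Cc1ccc(S(=O)(=O)[O-])cc1
F5 | step 8 | decaacetate of 16 (all ten phenolic oxygens acetylated) | CC(=O)Oc1cc(OC(C)=O)cc(Oc2c(OC(C)=O)cc(OC(C)=O)cc2Oc2c(OC(C)=O)cc(OC(C)=O)c(-c3c(OC(C)=O)cc(OC(C)=O)cc3OC(C)=O)c2OC(C)=O)c1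
A1 | alternative 1 | 1-(benzyloxy)-2-(ethynyloxy)-3,5-dimethoxybenzene | C#COc1c(OC)cc(OC)cc1OCc1ccccc1
A2 | alternative 1 | 3-ethoxycyclobut-2-en-1-one | CCOC1=CC(=O)C1
A3 | alternative 1 | 3-[2-(benzyloxy)-4,6-dimethoxyphenoxy]-5-ethoxyphenol | CCOc1cc(O)cc(Oc2c(OC)cc(OC)cc2OCc2ccccc2)c1
A4 | alternative 2 | 6,6'-(ethane-1,2-diyl)bis(4-methoxy-2H-pyran-2-one) | COC1=CC(=O)OC(CCC2=CC(OC)=CC(=O)O2)=C1
A5 | alternative 2 | 4,4'-dimethoxybiphenyl-2,2',6,6'-tetrol | COc1cc(O)c(-c2c(O)cc(OC)cc2O)c(O)c1
A6 | alternative 3 | 4-[(tert-butyldimethylsilyl)oxy]-4-(1-ethoxyethenyl)-3-methoxy-2-(2,4,6-trimethoxyphenyl)cyclobut-2-en-1-one (racemic) | C=C(OCC)C1(O[Si](C)(C)C(C)(C)C)C(OC)=C(c2c(OC)cc(OC)cc2OC)C1=O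
A7 | alternative 3 | 5-[(tert-butyldimethylsilyl)oxy]-4-ethoxy-2',4',6,6'-tetramethoxybiphenyl-2-ol | CCOc1cc(O)c(-c2c(OC)cc(OC)cc2OC)c(OC)c1O[Si](C)(C)C(C)(C)C
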